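**Retrosynthetic overview**
- Numbering: pyran O1, C2, C3, C4; benzene ring C4a, C5, C6, C7, C8, C8a; Cα is the carbonyl on C6 and Cβ the carbonyl on the anisyl ring.
- Feature used: in the chromene benzene ring, the run C5–C4a–C8a–C8 carries oxygen at C5, C8a and C8, which is the 1,3,4-oxygenation of methyl 4-methoxyacetoacetate. The remaining pair C6 (acyl) and C7 (H) corresponds to a terminal ynone.
- Late disconnections: Cβ=O comes from its dimethyl ketal. The pyran ring (bonds C4a–C4 and O1–C2) comes from 3-methylbut-2-enal and the C8a phenol.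
- Key disconnection: C8–C7 and C5–C6 form by [4+2] cycloaddition of the acetoacetate-derived bis(silyl enol ether) with HC≡C–CO–C(OMe)2–anisyl, and the adduct aromatises by loss of MeOSiMe3.
- Ring order: the anisyl ring is purchased, the chromene benzene ring is made first (step 6), and the pyran ring second (step 7).

Key step: step 6

Remark: 17 has no stereocentre. The enol-ether geometries of 2, 3 and 4 are drawn as single isomers, and any E/Z mixture converges because C5 and C8 end as aromatic carbons.
Remark: α,α-dimethoxy aryl ketones (10, 13, 16) are prone to photochemical α-cleavage, so steps 5 to 8 are run with exclusion of light.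

**Step 1**
Reactants: 1 methyl 4-methoxyacetoacetate
Product: 2 methyl (Z)-4-methoxy-3-(trimethylsilyloxy)but-2-enoate
Conditions: TMSCl, Et3N, toluene, rt, Ar; filter, distil
Reagents that add atoms: chlorotrimethylsilane, C[Si](C)(C)Cl
Why: Soft enolisation and O-silylation of a β-keto ester, in which Et3N removes the doubly activated C2 proton and TMSCl traps the ester-conjugated enolate on oxygen, so the enol ether forms towards C2 and not towards the CH2OMe group.

**Step 2**
Reactants: 2 methyl (Z)-4-methoxy-3-(trimethylsilyloxy)but-2-enoate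
Product: 4 (1Z,3Z)-1,4-dimethoxy-1,3-bis(trimethylsilyloxy)buta-1,3-diene, via lithium dienolate 3 (not isolated)
Conditions: LiN(i-Pr)2 (LDA), THF, −78 °C; TMSCl, −78 °C → rt; evaporate, hexane, filter under Ar, high vacuum; used without chromatography
Reagents that add atoms: chlorotrimethylsilane, C[Si](C)(C)Cl
Why: Standard second silylation of a β-keto ester silyl enol ether, in which the amide base removes the γ-proton (vinylogous to the ester, further acidified by OMe) to give the extended dienolate 3, and the hard silyl electrophile captures it at the ester oxygen as a silyl ketene acetal.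

**Step 3**
Reactants: 5 methyl 2-(4-methoxyphenyl)-2-oxoacetate
Product: 6 methyl 2,2-dimethoxy-2-(4-methoxyphenyl)acetate
Conditions: HC(OMe)3, cat. H2SO4, MeOH, reflux
Reagents that add atoms: trimethyl orthoformate, COC(OC)OC
Why: Acid-catalysed ketalisation with the orthoformate as water scavenger, in which the ketone is activated by the neighbouring ester, the anisyl ring stabilises the cationic stages, and the methyl ester only undergoes degenerate exchange in methanol.

**Step 4**
Reactants: 6 methyl 2,2-dimethoxy-2-(4-methoxyphenyl)acetate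
Product: 7 N,2,2-trimethoxy-2-(4-methoxyphenyl)-N-methylacetamide
Conditions: MeNH(OMe)·HCl, i-PrMgCl, THF, −20 °C → 0 °C
Reagents that add atoms: N,O-dimethylhydroxylamine hydrochloride, CNOC.Cl
Why: Weinreb amide formation by aminolysis of the ester with the magnesium amide made in the flask, in which the two α-alkoxy groups activate the hindered ester inductively and by chelation, and the basic medium leaves the ketal untouched.

**Step 5**
Reactants: 7 N,2,2-trimethoxy-2-(4-methoxyphenyl)-N-methylacetamide; 8 ethynylmagnesium bromide
Product: 10 1,1-dimethoxy-1-(4-methoxyphenyl)but-3-yn-2-one, via chelated tetrahedral magnesium adduct 9 (not isolated)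
Conditions: HC≡CMgBr, THF, 0 °C → rt; inverse quench into cold 1 M aq NaHSO4/Et2O, 0 °C, dark
Reagents that add atoms: ethynylmagnesium bromide 8, C#C[Mg]Br
Why: Weinreb ketone synthesis, in which the chelate 9 stops at mono-addition and releases the ynone only on quench, the cold acidic inverse quench protonates the liberated MeNH(OMe) before it can add to the terminal ynone, and the α-keto ketal should withstand a short biphasic contact with acid.

**Step 6**
Reactants: 4 (1Z,3Z)-1,4-dimethoxy-1,3-bis(trimethylsilyloxy)buta-1,3-diene; 10 1,1-dimethoxy-1-(4-methoxyphenyl)but-3-yn-2-one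
Product: 13 1-(2,4-dihydroxy-5-methoxyphenyl)-2,2-dimethoxy-2-(4-methoxyphenyl)ethan-1-one, via cyclohexa-1,4-diene cycloadduct 11 (not isolated), via mono-TMS aryl ether 12 (not isolated)
Conditions: 4 (excess), toluene, −20 °C → rt (→ 50 °C if conversion stalls), Ar, dark; then THF, 10% aq citric acid, 0 °C
Reagents that add atoms: none
Why: This is a normal-electron-demand Diels–Alder reaction in which the s-cis diene 4, with its HOMO raised by four oxygen substituents, adds across the acyl-activated triple bond of 10 in a concerted but strongly asynchronous [4+2] event with C8–C7 bonding ahead of C5–C6; a stepwise vinylogous Mukaiyama–Michael addition followed by closure of the allenolate carbon C6 onto the cationic C5 would reach the same adduct 11. The closest known reaction type is the cycloaddition of 1-alkoxy-1,3-bis(silyloxy)butadienes and related 1,1,3-trioxygenated dienes, 4-alkoxy members included, with alkynones and propiolates to give resorcinols. The one ring formed, the all-carbon six-membered benzene ring of the future chromene, is closed by intermolecular [4+2] cycloaddition, after which the mixed methyl silyl ketal at C5 of 11 expels MeOSiMe3 and the C8 hydrogen moves to oxygen to give 12; C5 has no hydrogen, so the C8 methoxy group cannot be eliminated and is kept. The regiochemistry needed (acyl-bearing C6 next to the C5 oxygen, C8–OMe next to C7–H) follows from polarity matching, because C8 is the terminus that receives the push of both C5 oxygens and the C8a oxygen, while C7 is the unsubstituted β-carbon of the ynone with the largest LUMO coefficient and the least hindrance. No stereocentre survives, since the sp3 centres C5 and C8 of 11 are erased on aromatisation, so endo/exo selectivity and diene geometry have no bearing on the product. Lewis-acid-free conditions and the shielding of Cα=O by the quaternary ketal carbon disfavour 1,2-addition and an aldol-type closure, and the citric acid wash only cleaves the last aryl silyl ether while the α-keto ketal should remain.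

**Step 7**
Reactants: 13 1-(2,4-dihydroxy-5-methoxyphenyl)-2,2-dimethoxy-2-(4-methoxyphenyl)ethan-1-one; 14 3-methylbut-2-enal
Product: 16 1-(5-hydroxy-8-methoxy-2,2-dimethyl-2H-chromen-6-yl)-2,2-dimethoxy-2-(4-methoxyphenyl)ethan-1-one, via ortho-quinone methide 15 (not isolated)
Conditions: Ca(OH)2, MeOH, rt → 40 °C, Ar, dark
Reagents that add atoms: 3-methylbut-2-enal 14, CC(C)=CC=O
Why: Base-mediated chromene annulation of a resorcinol with an enal (aldol-type attack of phenolate carbon C4a on the aldehyde, loss of water to 15, oxa-6π electrocyclisation forming O1–C2), well known for 2,4-dihydroxyaryl ketones; C4a is the only free carbon activated by both phenolic oxygens (C8 is blocked, C7 is meta to both), closure uses the C8a oxygen because the C5 oxygen stays chelated to Cα=O, and the basic medium cannot touch the ketal.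

**Step 8**
Reactants: 16 1-(5-hydroxy-8-methoxy-2,2-dimethyl-2H-chromen-6-yl)-2,2-dimethoxy-2-(4-methoxyphenyl)ethan-1-one
Product: 17 dielsianone, 1-(5-hydroxy-8-methoxy-2,2-dimethyl-2H-chromen-6-yl)-2-(4-methoxyphenyl)ethane-1,2-dione
Conditions: 1 M aq HCl, THF, rt, dark
Reagents that add atoms: water, O
Why: Acid-catalysed ketal hydrolysis, in which the p-anisyl group makes ionisation at Cβ feasible despite the adjacent carbonyl, so dilute acid at room temperature should suffice; the 2,2-dimethyl-2H-chromene, the aryl methyl ethers and the chelated phenol tolerate these conditions, and the excess of water drives any reversible capture of Cβ by C5–OH or methanol on to the open, hydrogen-bonded hydroxy-dione.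

**Compound list**
1 | methyl 4-methoxyacetoacetate | COCC(=O)CC(=O)OC | starting material
2 | methyl (Z)-4-methoxy-3-(trimethylsilyloxy)but-2-enoate | COC/C(O[Si](C)(C)C)=C/C(=O)OC | intermediate
3 | lithium dienolate of 2 (lithium 1,4-dimethoxy-3-(trimethylsilyloxy)buta-1,3-dien-1-olate) | CO/C(O[Li])=C/C(O[Si](C)(C)C)=C/OC | intermediate
4 | (1Z,3Z)-1,4-dimethoxy-1,3-bis(trimethylsilyloxy)buta-1,3-diene | CO/C(O[Si](C)(C)C)=C/C(O[Si](C)(C)C)=C/OC | intermediate
5 | methyl 2-(4-methoxyphenyl)-2-oxoacetate | COC(=O)C(=O)c1ccc(OC)cc1 | starting material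
6 | methyl 2,2-dimethoxy-2-(4-methoxyphenyl)acetate | COC(=O)C(OC)(OC)c1ccc(OC)cc1 | intermediate
7 | N,2,2-trimethoxy-2-(4-methoxyphenyl)-N-methylacetamide | CON(C)C(=O)C(OC)(OC)c1ccc(OC)cc1 | intermediate
8 | ethynylmagnesium bromide | C#C[Mg]Br | starting material
9 | bromomagnesium alkoxide of the tetrahedral adduct of 7 and 8 (racemic) | C#CC(O[Mg]Br)(N(C)OC)C(OC)(OC)c1ccc(OC)cc1 | intermediate
10 | 1,1-dimethoxy-1-(4-methoxyphenyl)but-3-yn-2-one | C#CC(=O)C(OC)(OC)c1ccc(OC)cc1 | intermediate
11 | 1-[3,6-dimethoxy-4,6-bis(trimethylsilyloxy)cyclohexa-1,4-dien-1-yl]-2,2-dimethoxy-2-(4-methoxyphenyl)ethan-1-one (racemic diastereomer mixture, both centres lost later) | COC1(O[Si](C)(C)C)C=C(O[Si](C)(C)C)C(OC)C=C1C(=O)C(OC)(OC)c1ccc(OC)cc1 | intermediate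
12 | 1-[2-hydroxy-5-methoxy-4-(trimethylsilyloxy)phenyl]-2,2-dimethoxy-2-(4-methoxyphenyl)ethan-1-one | COc1ccc(C(OC)(OC)C(=O)c2cc(OC)c(O[Si](C)(C)C)cc2O)cc1 | intermediate
13 | 1-(2,4-dihydroxy-5-methoxyphenyl)-2,2-dimethoxy-2-(4-methoxyphenyl)ethan-1-one | COc1ccc(C(OC)(OC)C(=O)c2cc(OC)c(O)cc2O)cc1 | intermediate
14 | 3-methylbut-2-enal | CC(C)=CC=O | starting material
15 | ortho-quinone methide: C8a ketone, exocyclic C4a=CH–CH=CMe2 with the vinyl group syn to C8a=O | COc1ccc(C(OC)(OC)C(=O)C2=C(O)/C(=C/C=C(C)C)C(=O)C(OC)=C2)cc1 | intermediate
16 | 1-(5-hydroxy-8-methoxy-2,2-dimethyl-2H-chromen-6-yl)-2,2-dimethoxy-2-(4-methoxyphenyl)ethan-1-one | COc1ccc(C(OC)(OC)C(=O)c2cc(OC)c3c(c2O)C=CC(C)(C)O3)cc1 | intermediate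
17 | dielsianone | COc1ccc(C(=O)C(=O)c2cc(OC)c3c(c2O)C=CC(C)(C)O3)cc1 | target

**Step count**
- Total step count: 8 (convergent: 2 steps to the diene, 3 to the ynone, 3 after union).
- Longest linear sequence: 6 steps (5 → 6 → 7 → 10 → 13 → 16 → 17).

**Steps most likely to fail**

1. **Step 6.**
   - The silyl groups of 4 may be lost to adventitious moisture before the diene meets the dienophile.
   - Bond formation may stop after C8–C7. The open-chain material may then close in the aldol sense (C4a onto Cα) or not close at all.
   - Aromatisation may proceed with loss of silanol instead of MeOSiMe3, which would leave C5 etherified.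
   - Fallback (sets out from 7, comes back at 13): the trioxygenated ring is bought rather than built. Commercial 4-methoxyresorcinol is dibenzylated (BnBr, K2CO3, DMF) to 2,4-bis(benzyloxy)-1-methoxybenzene F1. Bromination at the position ortho and para to the two benzyloxy groups (NBS, MeCN, 0 °C) gives 1-bromo-2,4-bis(benzyloxy)-5-methoxybenzene F2. Bromine–lithium exchange (n-BuLi, THF, −78 °C) and acylation with Weinreb amide 7 give 1-[2,4-bis(benzyloxy)-5-methoxyphenyl]-2,2-dimethoxy-2-(4-methoxyphenyl)ethan-1-one F3. Neutral hydrogenolysis (H2, Pd/C, EtOAc, rt) then frees both phenols and delivers 13.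

2. **Step 7.**
   - C-alkylation at C4a of the acyl-deactivated, doubly hydrogen-bonded resorcinol may be slow.
   - The enal may self-condense, and the electron-rich phenolate may oxidise in air.
   - Electrocyclisation may occur through the C5 oxygen.
   - Fallback (sets out from 13, comes back at 16): the oxygen is fixed first and the carbon bond made second. The non-chelated C8a hydroxyl is alkylated selectively with 3-chloro-3-methylbut-1-yne (K2CO3, KI, cat. CuI, acetone, 50 °C) to give 1-[2-hydroxy-5-methoxy-4-(2-methylbut-3-yn-2-yloxy)phenyl]-2,2-dimethoxy-2-(4-methoxyphenyl)ethan-1-one F4. Heating (N,N-diethylaniline or o-xylene, about 140 °C) triggers the aryl propargyl Claisen rearrangement to C4a, which is the only open ortho carbon. A 1,5-hydrogen shift and oxa-6π closure then give 16.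

3. **Step 5.**
   - The liberated N,O-dimethylhydroxylamine may add to the terminal ynone during the quench.
   - Addition to the amide next to the fully substituted ketal carbon may be slow.
   - The ketal may be partly lost in the acidic quench.
   - Fallback (sets out from 6, comes back at 10; it also bypasses step 4): the amine is avoided altogether. Ester 6 is reduced with i-Bu2AlH (CH2Cl2, −78 °C) to 2,2-dimethoxy-2-(4-methoxyphenyl)acetaldehyde F5. Addition of 8 (THF, 0 °C) gives racemic 1,1-dimethoxy-1-(4-methoxyphenyl)but-3-yn-2-ol F6. Oxidation of the propargylic alcohol (MnO2, CH2Cl2, rt, or Dess–Martin periodinane with NaHCO3) gives 10.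

**Further compounds**
F1 | step 6 | 2,4-bis(benzyloxy)-1-methoxybenzene | COc1ccc(OCc2ccccc2)cc1OCc1ccccc1
F2 | step 6 | 1-bromo-2,4-bis(benzyloxy)-5-methoxybenzene | COc1cc(Br)c(OCc2ccccc2)cc1OCc1ccccc1
F3 | step 6 | 1-[2,4-bis(benzyloxy)-5-methoxyphenyl]-2,2-dimethoxy-2-(4-methoxyphenyl)ethan-1-one | COc1ccc(C(OC)(OC)C(=O)c2cc(OC)c(OCc3ccccc3)cc2OCc2ccccc2)cc1
F4 | step 7 | 1-[2-hydroxy-5-methoxy-4-(2-methylbut-3-yn-2-yloxy)phenyl]-2,2-dimethoxy-2-(4-methoxyphenyl)ethan-1-one | COc1ccc(C(OC)(OC)C(=O)c2cc(OC)c(OC(C)(C)C#C)cc2O)cc1
F5 | step 5 | 2,2-dimethoxy-2-(4-methoxyphenyl)acetaldehyde | COc1ccc(C(OC)(OC)C=O)cc1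
F6 | step 5 | 1,1-dimethoxy-1-(4-methoxyphenyl)but-3-yn-2-ol (racemic) | C#CC(O)C(OC)(OC)c1ccc(OC)cc1
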